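**Strategy**

Ring B is built, not bought: cutting C1'–C6' and C2'–C3' turns it into a ring A aryl prop-1-ynyl ketone (C1', C2' and the methyl) and a four-carbon ketene-acetal silyloxydiene (C6', C5', C4', C3'). The feature exploited is the ring B pattern in which the acyl carbon C1' and the methyl carbon C2' are neighbours, with OMe at C6', OH at C4' para to the carbonyl, and H at C3' and C5'. One Diels–Alder/aromatization operation closes ring B with all three substituents in place. The precursor is the ynone whose ring A C2 phenol is masked as a methoxymethyl ether, so the same acidic work-up releases the target and no hydrogenation meets the aryl chloride.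

Key step: step 8

**Remarks**

- Numbering: ring A runs C1 (carbonyl-bearing), C2 (OH), C3 (Cl), C4 (OMe), C5 (H), C6 (OMe). Ring B runs C1' (carbonyl-bearing), C2' (CH3), C3' (H), C4' (OH), C5' (H), C6' (OMe).
- Protecting group: the C2 phenol must be masked, because a free ortho-hydroxyaryl ynone would close to a 2-methylchromone and would protonate the diene. A methoxymethyl ether is chosen because it is cleaved by the acid that finishes the key step; this avoids hydrogenolysis next to the aryl chloride and the diaryl ketone.
- Stereochemistry: the target has no stereocentre. Alcohol 7 is racemic and its centre is removed in step 5.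

**Route**

Step 1
Reactants: 1 3,5-dimethoxyphenol
Product: 2 2-chloro-3,5-dimethoxyphenol
Conditions: SO2Cl2 (1.0 equiv), 2,2,6,6-tetramethylpiperidine (5 mol %), toluene, 0 °C to rt
Reagents that add atoms: sulfuryl chloride, O=S(=O)(Cl)Cl
Why: Amine-catalysed ortho-selective electrophilic chlorination of a phenol, in which the N-chloroamine formed from SO2Cl2 is hydrogen-bonded to the phenol OH and should deliver chlorine to one of the two equivalent ortho carbons in preference to the para carbon, while one equivalent of reagent at low temperature limits dichlorination.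

Step 2
Reactants: 2 2-chloro-3,5-dimethoxyphenol
Product: 4 3-chloro-2-hydroxy-4,6-dimethoxybenzaldehyde, via salicyl alcohol 3 (not isolated)
Conditions: MgCl2 (anhydrous), Et3N, (CH2O)n, MeCN, reflux; then 1 M HCl
Reagents that add atoms: paraformaldehyde (formaldehyde unit), C=O
Why: Magnesium-mediated ortho-formylation of a phenol (Casnati–Skattebøl reaction), in which the magnesium phenoxide of 2 delivers formaldehyde to the only free ortho carbon and a second formaldehyde oxidizes the resulting salicyl alcohol 3 by Oppenauer-type hydride transfer, so the carbon between the two methoxy groups stays untouched.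

Step 3
Reactants: 4 3-chloro-2-hydroxy-4,6-dimethoxybenzaldehyde
Product: 5 3-chloro-4,6-dimethoxy-2-(methoxymethoxy)benzaldehyde
Conditions: MOMCl, i-Pr2NEt, CH2Cl2, 0 °C to rt
Reagents that add atoms: chloromethyl methyl ether, COCCl
Why: Williamson-type O-alkylation of the acidic chelated phenol by a highly reactive chloromethyl ether, giving an acetal-type ether that is stable to the Grignard reagent, to MnO2 and to heat.

Step 4
Reactants: 5 3-chloro-4,6-dimethoxy-2-(methoxymethoxy)benzaldehyde; 6 1-propynylmagnesium bromide
Product: 7 1-[3-chloro-4,6-dimethoxy-2-(methoxymethoxy)phenyl]but-2-yn-1-ol (racemic)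
Conditions: THF, 0 °C to rt; then sat. aq. NH4Cl
Reagents that add atoms: none
Why: Grignard 1,2-addition of a slim alkynyl nucleophile to the di-ortho-substituted aldehyde, assisted by chelation to the methoxymethyl oxygen, giving the carbinol centre as a racemate that step 5 removes.

Step 5
Reactants: 7 1-[3-chloro-4,6-dimethoxy-2-(methoxymethoxy)phenyl]but-2-yn-1-ol
Product: 8 1-[3-chloro-4,6-dimethoxy-2-(methoxymethoxy)phenyl]but-2-yn-1-one
Conditions: MnO2 (activated, excess), CH2Cl2, rt
Reagents that add atoms: none
Why: MnO2 oxidation of an alcohol that is both benzylic and propargylic, a neutral heterogeneous oxidation that should leave the methoxymethyl ether, the aryl chloride and the ynone untouched.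

Step 6
Reactants: 9 1,1-dimethoxyethene; 10 acetyl chloride
Product: 11 4,4-dimethoxybut-3-en-2-one
Conditions: Et3N, Et2O, 0 °C to rt (10 added slowly to 9 and Et3N)
Reagents that add atoms: none
Why: C-acylation of a ketene acetal at its nucleophilic β-carbon by an acid chloride, in which Et3N deprotonates the intermediate dimethoxycarbenium ion to restore the ketene acetal, the standard entry to acylketene acetals.

Step 7
Reactants: 11 4,4-dimethoxybut-3-en-2-one
Product: 12 1,1-dimethoxy-3-(trimethylsilyloxy)buta-1,3-diene
Conditions: TMSCl, Et3N, ZnCl2 (cat.), toluene, 40 °C; filtration and distillation under reduced pressure, no aqueous work-up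
Reagents that add atoms: chlorotrimethylsilane, C[Si](C)(C)Cl
Why: Soft enolization and O-silylation of a methyl ketone, the usual preparation of 2-silyloxybuta-1,3-dienes from vinylogous esters, which should give a single diene because the methyl group is the only enolizable position.

Step 8
Reactants: 8 1-[3-chloro-4,6-dimethoxy-2-(methoxymethoxy)phenyl]but-2-yn-1-one; 12 1,1-dimethoxy-3-(trimethylsilyloxy)buta-1,3-diene
Product: 16 (3-chloro-2-hydroxy-4,6-dimethoxyphenyl)(4-hydroxy-2-methoxy-6-methylphenyl)methanone, via cyclohexadiene ketal adduct 13 (not isolated), via aryl trimethylsilyl ether 14 (not isolated), via methoxymethyl benzophenone 15 (not isolated)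
Conditions: 12 (2.5 equiv), toluene, 100 °C, sealed vessel; then HCl (1.25 M in MeOH), 45 °C
Reagents that add atoms: none
Why: The electron-rich ketene-acetal diene 12 and the electron-poor alkyne of 8 combine in a concerted, strongly asynchronous (4+2) cycloaddition in which the diene CH2 terminus bonds to the methyl-bearing β-carbon (C2'–C3') and the ketal carbon to the α-carbon (C1'–C6'), closing the six-membered carbocycle of ring B as cyclohexa-1,4-diene 13. Adduct 13 should lose methanol by 1,4-elimination on heating to give aryl silyl ether 14, and anhydrous methanolic HCl, in which the ketal carbon can eliminate but cannot hydrolyse to a ketone, then removes the silyl group (15) and the ortho-carbonyl methoxymethyl ether (16). The closest known reaction type is the Diels–Alder reaction of 1,1-dialkoxy-3-silyloxybuta-1,3-dienes with acetylenic ketones and esters, which aromatizes to resorcinol monoalkyl ethers. No stereocentre is created. The one selectivity needed is regiochemical, and it is secured by matched polarization: the diene is most nucleophilic at its unsubstituted terminus, which is fed by the silyloxy group and by both methoxy groups, and the ynone is most electrophilic at its β-carbon, so OMe ends up ortho and OH para to the carbonyl. The alkyne lies outside the pocket formed by the C2 and C6 substituents of ring A, which shield the carbonyl against 1,2-addition without hindering the cycloaddition.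

**Compound list**

1 | 3,5-dimethoxyphenol | COc1cc(O)cc(OC)c1 | starting material
2 | 2-chloro-3,5-dimethoxyphenol | COc1cc(O)c(Cl)c(OC)c1 | intermediate
3 | 2-chloro-6-(hydroxymethyl)-3,5-dimethoxyphenol (present as its magnesium phenoxide) | OCc1c(O)c(Cl)c(OC)cc1OC | intermediate (not isolated)
4 | 3-chloro-2-hydroxy-4,6-dimethoxybenzaldehyde | O=Cc1c(O)c(Cl)c(OC)cc1OC | intermediate
5 | 3-chloro-4,6-dimethoxy-2-(methoxymethoxy)benzaldehyde | O=Cc1c(OCOC)c(Cl)c(OC)cc1OC | intermediate
6 | 1-propynylmagnesium bromide | CC#C[Mg]Br | starting material
7 | 1-[3-chloro-4,6-dimethoxy-2-(methoxymethoxy)phenyl]but-2-yn-1-ol (racemic) | CC#CC(O)c1c(OCOC)c(Cl)c(OC)cc1OC | intermediate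
8 | 1-[3-chloro-4,6-dimethoxy-2-(methoxymethoxy)phenyl]but-2-yn-1-one | CC#CC(=O)c1c(OCOC)c(Cl)c(OC)cc1OC | intermediate
9 | 1,1-dimethoxyethene | C=C(OC)OC | starting material
10 | acetyl chloride | CC(Cl)=O | starting material
11 | 4,4-dimethoxybut-3-en-2-one | CC(=O)C=C(OC)OC | intermediate
12 | 1,1-dimethoxy-3-(trimethylsilyloxy)buta-1,3-diene | COC(OC)=CC(=C)O[Si](C)(C)C | intermediate
13 | [3-chloro-4,6-dimethoxy-2-(methoxymethoxy)phenyl][6,6-dimethoxy-2-methyl-4-(trimethylsilyloxy)cyclohexa-1,4-dien-1-yl]methanone | COCOc1c(Cl)c(OC)cc(OC)c1C(=O)C1=C(C)CC(O[Si](C)(C)C)=CC1(OC)OC | intermediate (not isolated)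
14 | [3-chloro-4,6-dimethoxy-2-(methoxymethoxy)phenyl][2-methoxy-6-methyl-4-(trimethylsilyloxy)phenyl]methanone | COCOc1c(Cl)c(OC)cc(OC)c1C(=O)c1c(C)cc(O[Si](C)(C)C)cc1OC | intermediate (not isolated)
15 | [3-chloro-4,6-dimethoxy-2-(methoxymethoxy)phenyl](4-hydroxy-2-methoxy-6-methylphenyl)methanone | COCOc1c(Cl)c(OC)cc(OC)c1C(=O)c1c(C)cc(O)cc1OC | intermediate (not isolated)
16 | (3-chloro-2-hydroxy-4,6-dimethoxyphenyl)(4-hydroxy-2-methoxy-6-methylphenyl)methanone | COc1cc(OC)c(C(=O)c2c(C)cc(O)cc2OC)c(O)c1Cl | target

**Step count**

Total: 8 steps. Longest linear sequence: 6 steps (steps 1, 2, 3, 4, 5 and 8, from compound 1). The diene arm (steps 6 and 7) joins at step 8.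

**Steps most likely to fail**

Step 8. The cycloaddition at the methyl-substituted alkyne terminus may be too slow, so that the moisture-sensitive diene is consumed by hydrolysis or oligomerization first, or a Michael-type addition may occur without ring closure. The fallback gives up the ring construction and joins a preformed ring B by aryllithium addition; it sets out from compound 5 and comes back at compound 15.
- Commercial 3-methoxy-5-methylphenol is silylated (i-Pr3SiCl, imidazole, DMF) to triisopropyl(3-methoxy-5-methylphenoxy)silane F1.
- NBS in MeCN at 0 °C should brominate para to the bulky silyloxy group, between OMe and CH3, to give (4-bromo-3-methoxy-5-methylphenoxy)triisopropylsilane F2.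
- Bromine–lithium exchange (n-BuLi, THF, −78 °C) gives [2-methoxy-6-methyl-4-(triisopropylsilyloxy)phenyl]lithium F3.
- F3 adds to aldehyde 5 to give [3-chloro-4,6-dimethoxy-2-(methoxymethoxy)phenyl][2-methoxy-6-methyl-4-(triisopropylsilyloxy)phenyl]methanol F4 (racemic) after NH4Cl work-up.
- MnO2 in CH2Cl2 oxidizes the doubly benzylic alcohol to [3-chloro-4,6-dimethoxy-2-(methoxymethoxy)phenyl][2-methoxy-6-methyl-4-(triisopropylsilyloxy)phenyl]methanone F5.
- Bu4NF in THF at 0 °C removes the silyl group to give compound 15, which is carried through the methanolic HCl stage of step 8 to 16.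

Step 1. Chlorination may occur at the carbon para to the hydroxyl group, between the two methoxy groups, or a second chlorination may occur, which would erode the supply of 2. The fallback fixes the position by directed ortho-metalation; it sets out from compound 1 and comes back at compound 2.
- Compound 1 is converted (MOMCl, i-Pr2NEt, CH2Cl2) into 1,3-dimethoxy-5-(methoxymethoxy)benzene F6.
- n-BuLi in THF at 0 °C should lithiate next to the stronger directing methoxymethoxy group, between it and a methoxy group, to give [2,4-dimethoxy-6-(methoxymethoxy)phenyl]lithium F7.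
- Quenching with C2Cl6 gives 2-chloro-1,5-dimethoxy-3-(methoxymethoxy)benzene F8.
- Methanolic HCl at rt removes the acetal to give compound 2.

Step 6. The acylated dimethoxycarbenium intermediate may lose chloromethane (giving the β-keto ester instead of the ketene acetal), or a second acylation or polymerization of the ketene acetal may occur. The fallback builds the ketene acetal by substitution instead of acylation; it sets out from compound 10 and comes back at compound 11.
- Acetyl chloride 10 acylates 1,1-dichloroethene (AlCl3, CH2Cl2, 0 °C, Kondakov-type acylation) to give 4,4,4-trichlorobutan-2-one F9.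
- F9 loses hydrogen chloride on distillation to give 4,4-dichlorobut-3-en-2-one F10.
- Two successive addition–elimination reactions with sodium methoxide (NaOMe) in MeOH at 0 °C replace both vinylic chlorides to give compound 11.

**Further compounds**

F1 | step 8 | triisopropyl(3-methoxy-5-methylphenoxy)silane | COc1cc(C)cc(O[Si](C(C)C)(C(C)C)C(C)C)c1
F2 | step 8 | (4-bromo-3-methoxy-5-methylphenoxy)triisopropylsilane | COc1cc(O[Si](C(C)C)(C(C)C)C(C)C)cc(C)c1Br
F3 | step 8 | [2-methoxy-6-methyl-4-(triisopropylsilyloxy)phenyl]lithium | [Li]c1c(OC)cc(O[Si](C(C)C)(C(C)C)C(C)C)cc1C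
F4 | step 8 | [3-chloro-4,6-dimethoxy-2-(methoxymethoxy)phenyl][2-methoxy-6-methyl-4-(triisopropylsilyloxy)phenyl]methanol (racemic) | COCOc1c(Cl)c(OC)cc(OC)c1C(O)c1c(C)cc(O[Si](C(C)C)(C(C)C)C(C)C)cc1OC
F5 | step 8 | [3-chloro-4,6-dimethoxy-2-(methoxymethoxy)phenyl][2-methoxy-6-methyl-4-(triisopropylsilyloxy)phenyl]methanone | COCOc1c(Cl)c(OC)cc(OC)c1C(=O)c1c(C)cc(O[Si](C(C)C)(C(C)C)C(C)C)cc1OC
F6 | step 1 | 1,3-dimethoxy-5-(methoxymethoxy)benzene | COCOc1cc(OC)cc(OC)c1
F7 | step 1 | [2,4-dimethoxy-6-(methoxymethoxy)phenyl]lithium | [Li]c1c(OC)cc(OC)cc1OCOC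
F8 | step 1 | 2-chloro-1,5-dimethoxy-3-(methoxymethoxy)benzene | COCOc1cc(OC)cc(OC)c1Cl
F9 | step 6 | 4,4,4-trichlorobutan-2-one | CC(=O)CC(Cl)(Cl)Cl
F10 | step 6 | 4,4-dichlorobut-3-en-2-one | CC(=O)C=C(Cl)Cl
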